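(All runs were computed with constants of no real substance, noise included.)

The constant I want is the selectivity factor, which the earlier runs can supply before the flask is reckoned.

in all of them: substrate 27 mM; reagent 16.2 mM

|  | other conformer | remark | time |
|---|---|---|---|
| epsilon | 9 mM | run made earlier |  |
| alpha | 20 mM | run made earlier |  |
| flask | 13.5 mM |  | 10 h |

- epsilon (time / h: target / %, isomer of the product / %): 0.667: 3.4, 3.0; 2.00: 6.7, 4.1; 4.00: 11.5, 10.4; 6.00: 14.6, 8.7; 8.00: 15.1, 12.0
- alpha (time / h: target / %, isomer of the product / %): 0.667: 2.3, 3.4; 1.33: 3.9, 6.3; 2.50: 6.1, 9.7; 4.00: 7.0, 9.8; 8.00: 14.5, 11.9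

(standard deviation of a reading: 1 percentage point)

* share of target in target plus isomer of the product at 8.0 min
* share of target in target plus isomer of the product at 10 h

- candidate steps: substrate <-> other conformer; substrate + reagent <-> target; reagent + other conformer -> isomer of the product

Summing the first two readings of the epsilon run and scaling by its charges gives 0.474, target formed per isomer of the product formed at equal substrate and other conformer. The alpha run reads 0.473. The share of target is then s·substrate/(s·substrate + other conformer), which at the flask's charges gives 48.7%, my answer for 8.0 min.

The alpha run's share climbs from 40.4% to 54.9%, while the epsilon run's moves from 53.1% to 55.7%. I therefore read other conformer as passing into substrate, towards epsilon's ratio, and 48.7% becomes the floor for 10 h. Epsilon's charges in the rule give a ceiling of 58.7%. Since the flask charges more other conformer than epsilon, epsilon's last reading, 55.7%, tightens it. Going round again, the alpha run's last share, 54.9%, stands beside that reading, so I commit to the bracket from 48.7% to 55.7% for 10 h and name no point inside it.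

The forecast gives 48.5% and 58%, the second above my ceiling, on the ground: “The flask lies between the two, nearer epsilon”.

The flask gives 50.3% and 51.8%.

    substrate ⇌ other conformer (K = 0.330, k = 2.90 × 10⁻⁵ s⁻¹)
    substrate + reagent ⇌ target (K = 96.0 M⁻¹, k = 0.00110 M⁻¹ s⁻¹)
    reagent + other conformer → isomer of the product (k = 0.00220 M⁻¹ s⁻¹)

The flask's 10 h share lies above my floor and below my ceiling. On the neighbouring flask, charged with 8.1 mM of other conformer, the rule gives 61.2% at 8.0 min, and that flask stands at 62.5%. The rule's value now lies above epsilon's last reading, so the two bound the neighbouring flask the other way round. At 10 h, the neighbouring flask's share is 56.8%, between the two.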